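**Strategy.** Everything rests on excising ring B, the catechol ring fused to the seven-membered ring. Its two adjacent carbons, each para to an oxygen, are joined to the benzylic methines C8 and C9, which lie 1,5 to each other across two ortho carbons of the monophenolic ring C. One pot does both: a benzylic alcohol at C8, para to the ring C hydroxyl, becomes a p-quinone methide that a chiral phosphoric acid arylates with 1,2-bis(benzyloxy)benzene, and the C9 alkyne carbon, polarised by ring D, is then closed by gold-catalysed 7-endo hydroarylation. The precursor is an o-alkynylaryl carbinol with neither central ring formed; biaryl closure and convex-face hydrogenation follow.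

Key step: step 7

Labels used: ring A = resorcinol ring; ring B = catechol ring fused to the seven-membered ring; ring C = monohydroxy ring shared by the dihydrophenanthrene and the seven-membered ring; ring D = pendant catechol ring. C7 = CH2 of the dihydrophenanthrene; C8 = its CH, also part of the seven-membered ring; C9 = CH bearing ring D; C10 = CH2 of the seven-membered ring. In these labels the target is (8S,9R), with H8 and H9 cis on the seven-membered ring.

Remark on the chemistry: the sense of induction of the phosphoric acid in step 7 is not predicted here. The enantiomer that delivers (S)-C8 is the one to be used.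

Step 1
Reactants: 1 3-bromo-5-chlorophenol
Product: 2 (3-bromo-5-chlorophenoxy)triisopropylsilane
Conditions: TIPSCl, imidazole, DMF, rt
Reagents that add atoms: chlorotriisopropylsilane, CC(C)[Si](Cl)(C(C)C)C(C)C
Why: Standard silylation of a phenol; the bulky silyl ether should later shield both positions next to oxygen against metalation.

Step 2
Reactants: 2 (3-bromo-5-chlorophenoxy)triisopropylsilane
Product: 4 2-bromo-6-chloro-4-(triisopropylsilyloxy)benzaldehyde, via aryllithium 3 (not isolated)
Conditions: LiN(i-Pr)2, THF, −78 °C; DMF, −78 °C to rt; H2O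
Reagents that add atoms: N,N-dimethylformamide, CN(C)C=O
Why: Halogen-directed ortho-lithiation should remove the most acidic hydrogen, the one between bromine and chlorine, and formylation of the aryllithium with DMF then installs the future C8.

Step 3
Reactants: 5 3,4-bis(benzyloxy)benzaldehyde
Product: 6 1,2-bis(benzyloxy)-4-ethynylbenzene
Conditions: dimethyl (1-diazo-2-oxopropyl)phosphonate, K2CO3, MeOH, rt
Reagents that add atoms: dimethyl (1-diazo-2-oxopropyl)phosphonate, COP(=O)(OC)C(=[N+]=[N-])C(C)=O
Why: Seyferth–Gilbert homologation with the Ohira–Bestmann reagent turns the aldehyde into the terminal alkyne under mild base that leaves benzyl ethers untouched.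

Step 4
Reactants: 4 2-bromo-6-chloro-4-(triisopropylsilyloxy)benzaldehyde; 6 1,2-bis(benzyloxy)-4-ethynylbenzene
Product: 7 2-{[3,4-bis(benzyloxy)phenyl]ethynyl}-6-chloro-4-(triisopropylsilyloxy)benzaldehyde
Conditions: Pd(PPh3)2Cl2 (3 mol %), CuI (5 mol %), Et3N, THF, 50 °C
Reagents that add atoms: none
Why: Sonogashira coupling should occur only at the C–Br bond, which is activated by the ortho formyl group and adds to palladium far faster than the C–Cl bond kept for step 8.

Step 5
Reactants: 8 3,5-bis(benzyloxy)benzyl bromide; 7 2-{[3,4-bis(benzyloxy)phenyl]ethynyl}-6-chloro-4-(triisopropylsilyloxy)benzaldehyde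
Product: 10 rac-2-[3,5-bis(benzyloxy)phenyl]-1-[2-{[3,4-bis(benzyloxy)phenyl]ethynyl}-6-chloro-4-(triisopropylsilyloxy)phenyl]ethan-1-ol, via benzylzinc bromide 9 (not isolated)
Conditions: Zn dust, LiCl, THF, 0 °C; then 7, MgCl2, THF, 0 °C to rt; H2O
Reagents that add atoms: none
Why: Zinc insertion into the benzylic bromide gives a benzylzinc reagent whose MgCl2-accelerated addition to the aldehyde should tolerate aryl chloride, alkyne and silyl ether; the carbinol centre is formed racemic and is erased in step 7.

Step 6
Reactants: 10 rac-2-[3,5-bis(benzyloxy)phenyl]-1-[2-{[3,4-bis(benzyloxy)phenyl]ethynyl}-6-chloro-4-(triisopropylsilyloxy)phenyl]ethan-1-ol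
Product: 11 rac-4-{2-[3,5-bis(benzyloxy)phenyl]-1-hydroxyethyl}-3-{[3,4-bis(benzyloxy)phenyl]ethynyl}-5-chlorophenol
Conditions: Bu4NF, AcOH, THF, 0 °C
Reagents that add atoms: none
Why: Fluoride cleaves the aryl silyl ether, and the acetic acid buffer should keep the benzylic alkoxide from adding to the neighbouring alkyne.

Step 7
Reactants: 11 rac-4-{2-[3,5-bis(benzyloxy)phenyl]-1-hydroxyethyl}-3-{[3,4-bis(benzyloxy)phenyl]ethynyl}-5-chlorophenol; 12 1,2-bis(benzyloxy)benzene
Product: 15 (5S)-7,8-bis(benzyloxy)-5-[3,5-bis(benzyloxy)benzyl]-10-[3,4-bis(benzyloxy)phenyl]-4-chloro-5H-dibenzo[a,d][7]annulen-2-ol, via para-quinone methide 13 (not isolated), via C8-arylated alkynylphenol 14 (not isolated)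
Conditions: TRIP [3,3'-bis(2,4,6-triisopropylphenyl)-1,1'-binaphthyl-2,2'-diyl hydrogen phosphate] (10 mol %; enantiomer chosen for (S)-C8), 12 (10 equiv), 4 Å MS, CH2Cl2, 0 °C to rt; then (t-Bu)2(biphenyl-2-yl)PAu(NCMe)SbF6 (5 mol %), 40 °C
Reagents that add atoms: none
Why: The phosphoric acid dehydrates 11 to the p-quinone methide 13 and holds it by a hydrogen bond at the ring C oxygen while 12 adds through a carbon para to an ether oxygen to the exocyclic carbon C8 (Friedel–Crafts 1,6-addition, first ring B bond) to give 14; the cationic gold complex then activates the alkyne, and the ring B carbon that is ortho to the new bond and para to the second oxygen attacks C9 anti to gold, protodeauration giving 15 (second ring B bond). The closest known reaction types are the chiral phosphoric acid-catalysed arylation of p-quinone methides generated in situ from p-hydroxybenzyl alcohols and the gold-catalysed intramolecular hydroarylation of aryl alkynes. The seven-membered ring closes in the 7-endo-dig mode. C8 is the only stereocentre formed and is to be set under catalyst control by the chiral phosphate bound to the quinone methide oxygen, (S) being required, while C9 stays trigonal until step 9. The step needs arylation by 12 and not by ring A of a second molecule, which the excess of 12 and the crowding should secure (every free position of ring A is flanked by two substituents and C8 is itself flanked by chlorine and the alkynyl group), and it needs 7-endo over 6-exo closure, which the para oxygen of ring D should secure by placing the positive charge of the activated alkyne on C9. Gold is added only after 11 is consumed, so that neither the carbinol oxygen nor a styrene formed by elimination can attack the activated alkyne.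

Step 8
Reactants: 15 (5S)-7,8-bis(benzyloxy)-5-[3,5-bis(benzyloxy)benzyl]-10-[3,4-bis(benzyloxy)phenyl]-4-chloro-5H-dibenzo[a,d][7]annulen-2-ol
Product: 16 hexabenzyl ether of 9,10-didehydro-17: (8S), C9=C10 double bond, free hydroxyl on ring C, benzyl ethers on rings A, B and D
Conditions: Pd(OAc)2 (10 mol %), PCy3·HBF4 (20 mol %), K2CO3, DMA, 130 °C
Reagents that add atoms: none
Why: Intramolecular palladium-catalysed direct arylation (concerted metalation–deprotonation) should close the six-membered ring onto either of the two equivalent ring A C–H bonds next to C7; the alternative closure onto ring B to a fluorene is geometrically excluded by the seven-membered ring, and C8 is not touched.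

Step 9
Reactants: 16 hexabenzyl ether of 9,10-didehydro-17
Product: 17 target CNP0306974.2, (8S,9R)
Conditions: H2 (3 atm), Pd/C, THF–MeOH, rt
Reagents that add atoms: none
Why: In 16 the dihydrophenanthrene ring locks C7 pseudo-equatorial, so H8 is the flagpole hydrogen on the convex face of the tub-shaped dibenzocycloheptene; heterogeneous syn-hydrogenation of C9=C10 from that open face should place H9 cis to H8 and so give (9R), while the same conditions hydrogenolyse the six benzyl ethers.

**Compound list**

1 | 3-bromo-5-chlorophenol | Oc1cc(Br)cc(Cl)c1 | starting material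
2 | (3-bromo-5-chlorophenoxy)triisopropylsilane | CC(C)[Si](Oc1cc(Br)cc(Cl)c1)(C(C)C)C(C)C | intermediate
3 | [2-bromo-6-chloro-4-(triisopropylsilyloxy)phenyl]lithium | [Li]c1c(Br)cc(O[Si](C(C)C)(C(C)C)C(C)C)cc1Cl | intermediate
4 | 2-bromo-6-chloro-4-(triisopropylsilyloxy)benzaldehyde | O=Cc1c(Br)cc(O[Si](C(C)C)(C(C)C)C(C)C)cc1Cl | intermediate
5 | 3,4-bis(benzyloxy)benzaldehyde | O=Cc1ccc(OCc2ccccc2)c(OCc2ccccc2)c1 | starting material
6 | 1,2-bis(benzyloxy)-4-ethynylbenzene | C#Cc1ccc(OCc2ccccc2)c(OCc2ccccc2)c1 | intermediate
7 | 2-{[3,4-bis(benzyloxy)phenyl]ethynyl}-6-chloro-4-(triisopropylsilyloxy)benzaldehyde | O=Cc1c(C#Cc2ccc(OCc3ccccc3)c(OCc3ccccc3)c2)cc(O[Si](C(C)C)(C(C)C)C(C)C)cc1Cl | intermediate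
8 | 3,5-bis(benzyloxy)benzyl bromide | BrCc1cc(OCc2ccccc2)cc(OCc2ccccc2)c1 | starting material
9 | [3,5-bis(benzyloxy)benzyl]zinc bromide | Br[Zn]Cc1cc(OCc2ccccc2)cc(OCc2ccccc2)c1 | intermediate
10 | rac-2-[3,5-bis(benzyloxy)phenyl]-1-[2-{[3,4-bis(benzyloxy)phenyl]ethynyl}-6-chloro-4-(triisopropylsilyloxy)phenyl]ethan-1-ol | OC(Cc1cc(OCc2ccccc2)cc(OCc2ccccc2)c1)c1c(C#Cc2ccc(OCc3ccccc3)c(OCc3ccccc3)c2)cc(O[Si](C(C)C)(C(C)C)C(C)C)cc1Cl | intermediate
11 | rac-4-{2-[3,5-bis(benzyloxy)phenyl]-1-hydroxyethyl}-3-{[3,4-bis(benzyloxy)phenyl]ethynyl}-5-chlorophenol | OC(Cc1cc(OCc2ccccc2)cc(OCc2ccccc2)c1)c1c(C#Cc2ccc(OCc3ccccc3)c(OCc3ccccc3)c2)cc(O)cc1Cl | intermediate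
12 | 1,2-bis(benzyloxy)benzene | c1ccc(COc2ccccc2OCc2ccccc2)cc1 | starting material
13 | 4-{2-[3,5-bis(benzyloxy)phenyl]ethylidene}-3-{[3,4-bis(benzyloxy)phenyl]ethynyl}-5-chlorocyclohexa-2,5-dien-1-one | O=C1C=C(Cl)C(=CCc2cc(OCc3ccccc3)cc(OCc3ccccc3)c2)C(C#Cc2ccc(OCc3ccccc3)c(OCc3ccccc3)c2)=C1 | intermediate
14 | 4-{(1S)-1-[3,4-bis(benzyloxy)phenyl]-2-[3,5-bis(benzyloxy)phenyl]ethyl}-3-{[3,4-bis(benzyloxy)phenyl]ethynyl}-5-chlorophenol | Oc1cc(Cl)c(c(C#Cc2ccc(OCc3ccccc3)c(OCc3ccccc3)c2)c1)[C@@H](Cc1cc(OCc2ccccc2)cc(OCc2ccccc2)c1)c1ccc(OCc2ccccc2)c(OCc2ccccc2)c1 | intermediate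
15 | (5S)-7,8-bis(benzyloxy)-5-[3,5-bis(benzyloxy)benzyl]-10-[3,4-bis(benzyloxy)phenyl]-4-chloro-5H-dibenzo[a,d][7]annulen-2-ol | Oc1cc(Cl)c2c(c1)C=C(c1ccc(OCc3ccccc3)c(OCc3ccccc3)c1)c1cc(OCc3ccccc3)c(OCc3ccccc3)cc1[C@@H]2Cc1cc(OCc2ccccc2)cc(OCc2ccccc2)c1 | intermediate
16 | hexabenzyl ether of 9,10-didehydro-17: (8S), C9=C10 double bond, free hydroxyl on ring C, benzyl ethers on rings A, B and D | O(Cc1ccccc1)c1cc(OCc2ccccc2)c2c(c1)C[C@H]1c3cc(OCc4ccccc4)c(OCc4ccccc4)cc3C(c3ccc(OCc4ccccc4)c(OCc4ccccc4)c3)=Cc3cc(O)cc-2c31 | intermediate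
17 | CNP0306974.2, (8S,9R), H8 and H9 cis | Oc1cc(O)c2c(c1)C[C@H]1c3cc(O)c(O)cc3[C@@H](c3ccc(O)c(O)c3)Cc3cc(O)cc-2c31 | target

**Totals.** Total step count: 9. Longest linear sequence: 8 steps (1, 2, 4, 5, 6, 7, 8, 9).

**Steps most likely to fail**

1. Step 7. The intermolecular 1,6-addition may show weak enantioface discrimination, because 12 offers no hydrogen-bond donor to anchor it to the catalyst; oligomerisation through ring A is a second danger. Fallback: setting out from 11, the annulation is run with diphenyl phosphate in place of the chiral acid, followed by the same gold stage, to give the racemic dibenzocycloheptenol F1. DDQ in CH2Cl2 at 0 °C should then abstract the C8 hydride of F1, which lies para to the free phenol, and give the ring C para-quinone methide F2. Asymmetric transfer hydrogenation of F2 with diethyl 2,6-dimethyl-1,4-dihydropyridine-3,5-dicarboxylate (Hantzsch ester) and TRIP (whichever enantiomer gives (S)-C8 in this reduction) returns the hydride to C8 under catalyst control; here the hydride donor is hydrogen-bonded to the phosphate. The fallback comes back to the route at 15.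

2. Step 8. Oxidative addition into the hindered aryl chloride may be slow, with protodechlorination or catalyst inhibition by the phenoxide taking over. Fallback: setting out from 15, the aryl radical is generated without palladium by photoinduced electron transfer (10-phenylphenothiazine 10 mol %, Cs2CO3, DMSO, 365 nm). Homolytic aromatic substitution on ring A and rearomatisation should give 16 directly, where the fallback rejoins the route; it makes no new compound, hence the entry F0.

3. Step 9. Facial selectivity on the metal surface may be poor, or reduction of the hindered triaryl alkene may stall while the benzyl ethers are already cleaved. Fallback: setting out from 16, ionic hydrogenation (Et3SiH, CF3CO2H, CH2Cl2, −20 °C) protonates C10 and delivers hydride from the bulky silane to the convex face of the C9 diarylmethyl cation. This should give the saturated (8S,9R)-hexabenzyl ether F3; hydrogenolysis of F3 (H2, Pd/C, THF–MeOH) then comes back to the route at 17.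

**Further compounds**

F1 | step 7 | racemic dibenzocycloheptenol (racemate of 15) | Oc1cc(Cl)c2c(c1)C=C(c1ccc(OCc3ccccc3)c(OCc3ccccc3)c1)c1cc(OCc3ccccc3)c(OCc3ccccc3)cc1C2Cc1cc(OCc2ccccc2)cc(OCc2ccccc2)c1
F2 | step 7 | ring C para-quinone methide of 15 (C8 doubly bonded to ring C, ring C as 4-chlorocyclohexadienone) | O=C1C=C(Cl)C2=C(Cc3cc(OCc4ccccc4)cc(OCc4ccccc4)c3)c3cc(OCc4ccccc4)c(OCc4ccccc4)cc3C(c3ccc(OCc4ccccc4)c(OCc4ccccc4)c3)=CC2=C1
F0 | step 8 | none | none
F3 | step 9 | saturated (8S,9R)-hexabenzyl ether of 17 (free hydroxyl on ring C) | O(Cc1ccccc1)c1cc(OCc2ccccc2)c2c(c1)C[C@H]1c3cc(OCc4ccccc4)c(OCc4ccccc4)cc3[C@@H](c3ccc(OCc4ccccc4)c(OCc4ccccc4)c3)Cc3cc(O)cc-2c31
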